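Readings and results were generated by integration with made-up constants.

| flask | left-handed substrate | right-handed substrate | gas | free catalyst | remark | time |
|---|---|---|---|---|---|---|
| alder | 1 M | 1 M | 200 mM (held) | 0.05 mol% | run made earlier |  |
| oak | 1 M | 1 M | 200 mM (held) | 0.075 mol% | run made earlier |  |
| birch | 2 M | 2 M | 200 mM (held) | 0.1 mol% | run made earlier |  |
| flask | 1.0 M | 1.0 M | 200 mM (held) | 0.1 mol% |  | 10 min |

| run | time / min | left-handed product / % | right-handed product / % |
|---|---|---|---|
| alder | 1.00 | 2.1 | 1.2 |
| alder | 2.50 | 8.3 | 0.4 |
| alder | 3.00 | 9.4 | 3.0 |
| alder | 5.00 | 15.6 | 5.1 |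
| alder | 6.00 | 15.6 | 7.1 |
| alder | 8.00 | 20.9 | 11.2 |
| oak | 1.00 | 4.0 | 0.5 |
| oak | 2.50 | 13.4 | 1.4 |
| oak | 3.00 | 13.8 | 3.1 |
| oak | 5.00 | 20.7 | 7.9 |
| oak | 6.00 | 24.0 | 11.7 |
| oak | 8.00 | 27.5 | 15.8 |
| birch | 1.50 | 9.6 | 1.2 |
| birch | 3.00 | 13.2 | 3.9 |
| birch | 5.00 | 23.1 | 9.7 |
| birch | 6.00 | 25.1 | 11.4 |
| birch | 8.00 | 29.5 | 16.7 |

(scatter of a reading: 1 percentage point)

- free catalyst is single-handed; left-handed substrate and right-handed substrate are mirror images of each other, charged as a racemate, each of them at the stated concentration
- at the start none of reagent is dissolved
- steps that have been proposed: free catalyst + right-handed substrate <-> catalyst intermediate B; free catalyst + left-handed substrate <-> catalyst intermediate A; reagent + catalyst intermediate B -> free catalyst + right-handed product; left-handed product <-> right-handed product; reagent + free catalyst -> spent catalyst; reagent + catalyst intermediate A -> free catalyst + left-handed product; gas <-> reagent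
- an excess is the difference of the two amounts in percent of their sum
- an excess is below zero if the other one leads

* excess of left-handed product over right-handed product in the product at 12 s
* excess of left-handed product over right-handed product in the product at 10 min
* part of the left-handed substrate and right-handed substrate charged together that has reacted at 10 min

The constants of the proposed steps are unknown, but the runs give a working one: the share of the charge turned into product per minute, which over the first 5.00 min is larger in oak, at the higher loading of free catalyst, than in alder. The excess of left-handed product over right-handed product at 8.00 min reads 30.2%, 27.0% and 27.7% in alder, oak and birch, at different conversions. So right-handed product is taken here as left-handed product turned over with time, and both products count against the left-handed substrate, as in a kinetic resolution.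

Alder's two products at 5.00 min, scaled to the flask's loading and to 10 min, then divided by the left-handed substrate's half of the charge, give the budget number: the product the catalyst can make in the time, as a fraction of the left-handed charge, 1.66. Oak gives 1.53 and birch 1.31. Each stands above 1, so this reckoning puts the reacted part of the flask near 50.0%, where the left-handed charge is used up. For the excess one number is not enough: it holds no clock for the turning over of product, so the excess at 12 s is out of its reach, and the excess at 10 min is placed below those readings by their trend.

The forecast gives 88%, 16% and 60%, and says that “the catalyst is near saturation, with little deactivation”; its reacted part stands above this reckoning's figure.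

The flask gives 96.9%, 11.7% and 50.2%.

    free catalyst + right-handed substrate ⇌ catalyst intermediate B (K = 1.00 M⁻¹, k = 130 M⁻¹ s⁻¹)
    free catalyst + left-handed substrate ⇌ catalyst intermediate A (K = 21.0 M⁻¹, k = 77.4 M⁻¹ s⁻¹)
    reagent + catalyst intermediate B → free catalyst + right-handed product (k = 0.484 M⁻¹ s⁻¹)
    left-handed product ⇌ right-handed product (k = 0.00333 s⁻¹)
    reagent + free catalyst → spent catalyst (k = 0.00854 M⁻¹ s⁻¹)
    reagent + catalyst intermediate A → free catalyst + left-handed product (k = 20.7 M⁻¹ s⁻¹)
    gas ⇌ reagent, rate k7*(csat - [reagent]) (kL = 0.0626 s⁻¹)

With 1.66 reckoned, the reacted part of the flask stands at 50.2% against the reckoned 50.0%, and less of its left-handed substrate than of its right-handed remains unbound, 0.69% against 99%. The neighbour flask, at 0.025 mol% free catalyst, gets 0.414 by the same reckoning, below 1, which means 41.4% of its left-handed substrate used and 20.7% of the whole charge reacted. In that flask 43.4% of the left-handed substrate is no longer unbound and 21.8% of the whole charge has reacted, with unbound right-handed substrate at 99.9% of its charge.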